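**Plan**

- Retrosynthesis: the two outer phenols are unmasked last from methyl ethers; the two C–Br bonds of the central ring are cut back to C–CO2H; the two central-ring C–O(aryl) bonds are cut to a 2,5-dibromo-3,6-bis(ethoxycarbonyl)benzoquinone and two molecules of 2,3,5-tribromo-4-methoxyphenol.
- Enabling feature: on the central ring the two bromine-bearing carbons are para to each other and each is ortho to a hydroxyl-bearing carbon. These are the positions of the carboxyl carbons in 2,5-dihydroxyterephthalic acid, so each CO2H can be exchanged for Br by ipso attack.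
- Forward: no ring is built. The central ring comes from diethyl 2,5-dihydroxyterephthalate (brominated, then oxidised to the quinone); each outer ring comes from 2,6-dibromoanisole (C–H borylation/oxidation, then one ortho-bromination).
- Both phenoxides are joined to the quinone in one operation; reduction, ester hydrolysis, double bromodecarboxylation and O-demethylation follow.
- Stereochemistry: the target has no stereocentre, axis or configured double bond; it is achiral and nothing has to be set.

Key step: step 8

Assumption: 1 and 4 are purchased (4 replaces an aldehyde-based entry to the outer phenol because the borylation route is shorter and regiochemically unambiguous); quinone 3 is prepared immediately before use.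

**Route**

Step 1
Reactants: 1 diethyl 2,5-dihydroxyterephthalate
Product: 2 diethyl 2,5-dibromo-3,6-dihydroxyterephthalate
Conditions: Br2 (2.2 equiv), AcOH, rt to 50 °C
Reagents that add atoms: bromine, BrBr
Why: Electrophilic aromatic bromination at the only two ring C–H positions, each ortho to a phenolic OH, so the regiochemistry is forced; if bromine first oxidised the hydroquinone, HBr addition to that quinone would give the same product.

Step 2
Reactants: 2 diethyl 2,5-dibromo-3,6-dihydroxyterephthalate
Product: 3 diethyl 2,5-dibromo-3,6-dioxocyclohexa-1,4-diene-1,4-dicarboxylate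
Conditions: (NH4)2Ce(NO3)6 (2.2 equiv), MeCN/H2O, 0 °C, prompt extraction into CH2Cl2
Reagents that add atoms: none
Why: Hydroquinone-to-quinone oxidation with a one-electron oxidant strong enough for this electron-poor, hydrogen-bonded hydroquinone; short cold contact with water should keep the very electrophilic bromoquinone from hydrating.

Step 3
Reactants: 4 2,6-dibromoanisole
Product: 6 3,5-dibromo-4-methoxyphenol, via aryl pinacol boronate 5 (not isolated)
Conditions: [Ir(OMe)(cod)]2 (1.5 mol%), dtbpy (3 mol%), B2pin2 (0.55 equiv), THF, 80 °C; then Oxone, acetone/H2O, rt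
Reagents that add atoms: potassium peroxymonosulfate (active part of Oxone, supplies the phenol oxygen), [K+].[O-]S(=O)(=O)OO; bis(pinacolato)diboron (supplies the boronate of intermediate 5 only), CC1(C)OB(OC1(C)C)B1OC(C)(C)C(C)(C)O1
Why: Iridium-catalysed aromatic C–H borylation is sterically governed and should hit only C4 of 4, the one C–H without an ortho substituent, leaving C–Br intact; peroxymonosulfate then oxidises C–B to C–OH in the same pot.

Step 4
Reactants: 6 3,5-dibromo-4-methoxyphenol
Product: 7 2,3,5-tribromo-4-methoxyphenol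
Conditions: NBS (1.0 equiv), i-Pr2NH (10 mol%), CH2Cl2, 0 °C
Reagents that add atoms: N-bromosuccinimide, O=C1CCC(=O)N1Br
Why: Amine-catalysed ortho-selective electrophilic bromination of a phenol; the para position is blocked by OMe, the two ortho positions are equivalent, and one equivalent of NBS plus the deactivating third bromine should stop the reaction at the monobromide.

Step 5
Reactants: 3 diethyl 2,5-dibromo-3,6-dioxocyclohexa-1,4-diene-1,4-dicarboxylate; 7 2,3,5-tribromo-4-methoxyphenol (2 equiv)
Product: 8 diethyl 3,6-dioxo-2,5-bis(2,3,5-tribromo-4-methoxyphenoxy)cyclohexa-1,4-diene-1,4-dicarboxylate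
Conditions: 7 (2.1 equiv), NaH (2.05 equiv), THF, 0 °C; then 3, −40 °C to rt
Reagents that add atoms: none
Why: Addition–elimination (vinylogous acyl substitution) of phenoxide at the two C–Br carbons, each β to a ring carbonyl and to an ester carbonyl, as in the known conversion of tetrahaloquinones into 2,5-bis(aryloxy)quinones; the pre-formed, weakly basic phenoxide should leave the esters alone.

Step 6
Reactants: 8 diethyl 3,6-dioxo-2,5-bis(2,3,5-tribromo-4-methoxyphenoxy)cyclohexa-1,4-diene-1,4-dicarboxylate
Product: 9 diethyl 2,5-dihydroxy-3,6-bis(2,3,5-tribromo-4-methoxyphenoxy)terephthalate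
Conditions: Na2S2O4, EtOAc/H2O, rt
Reagents that add atoms: none
Why: Dithionite reduction of a quinone to its hydroquinone, which does not touch aryl bromides, esters or ethers and should give an air-stable, hydrogen-bonded dihydroxyterephthalate.

Step 7
Reactants: 9 diethyl 2,5-dihydroxy-3,6-bis(2,3,5-tribromo-4-methoxyphenoxy)terephthalate
Product: 10 2,5-dihydroxy-3,6-bis(2,3,5-tribromo-4-methoxyphenoxy)terephthalic acid
Conditions: KOH (10 equiv), EtOH/H2O, 80 °C, degassed, N2; then 2 M HCl, 0 °C
Reagents that add atoms: potassium hydroxide, [K+].[OH-]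
Why: Alkaline ester hydrolysis (BAc2 saponification) under exclusion of air; the central ring is an electron-rich dianion and so inert to nucleophilic aromatic substitution, the oxygen ortho substituents are small enough to admit hydroxide, and cold acidification avoids protodecarboxylation.

Step 8
Reactants: 10 2,5-dihydroxy-3,6-bis(2,3,5-tribromo-4-methoxyphenoxy)terephthalic acid
Product: 12 2,5-dibromo-3,6-bis(2,3,5-tribromo-4-methoxyphenoxy)benzene-1,4-diol, via dibromoquinone 11 (not isolated)
Conditions: Br2 (3.1 equiv), AcOH–CH2Cl2, rt; then aq. Na2S2O4, EtOAc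
Reagents that add atoms: bromine, BrBr
Why: This is the electrophilic ipso-bromodecarboxylation known for salicylic and other ortho-hydroxybenzoic acids: bromine attacks each carboxyl-bearing carbon of the central ring, which is ortho to a free OH, to give a 6-bromo-6-carboxycyclohexa-2,4-dienone, a β-keto acid that loses CO2 and re-aromatises with the new C–Br bond. The third equivalent of bromine oxidises the resulting electron-rich hydroquinone to quinone 11, and dithionite in the work-up returns it to 12, so the outcome does not depend on stopping at the hydroquinone level. If oxidation to the quinone diacid runs ahead, the HBr formed in the unbuffered medium can reduce it back or add bromide at the carboxyl-bearing quinone carbon, and that adduct, again a β-keto acid, decarboxylates to the same bromohydroquinone. No ring is closed and no stereocentre is formed. The step needs substitution at the two carboxyl carbons only: the central ring has no C–H, and each outer ring carries three bromines, a methyl-capped oxygen and a single C–H next to the bridging ether oxygen, so it should be too deactivated to react at room temperature without a Lewis acid.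

Step 9
Reactants: 12 2,5-dibromo-3,6-bis(2,3,5-tribromo-4-methoxyphenoxy)benzene-1,4-diol
Product: 13 2,5-dibromo-3,6-bis(2,3,5-tribromo-4-hydroxyphenoxy)benzene-1,4-diol
Conditions: BBr3 (8 equiv), CH2Cl2, −78 °C to rt; then ice-water
Reagents that add atoms: none
Why: Lewis-acid cleavage of aryl methyl ethers with BBr3 (bromide attacks the methyl group of the O–B complex); diaryl ethers and C–Br bonds are inert and the hydroquinone hydroxyls only form borates that hydrolyse on work-up, giving the target.

**Compound list**

1 | diethyl 2,5-dihydroxyterephthalate | CCOC(=O)c1cc(O)c(C(=O)OCC)cc1O | starting material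
2 | diethyl 2,5-dibromo-3,6-dihydroxyterephthalate | CCOC(=O)c1c(Br)c(O)c(C(=O)OCC)c(Br)c1O | intermediate
3 | diethyl 2,5-dibromo-3,6-dioxocyclohexa-1,4-diene-1,4-dicarboxylate | CCOC(=O)C1=C(Br)C(=O)C(C(=O)OCC)=C(Br)C1=O | intermediate
4 | 2,6-dibromoanisole (1,3-dibromo-2-methoxybenzene) | COc1c(Br)cccc1Br | starting material
5 | 2-(3,5-dibromo-4-methoxyphenyl)-4,4,5,5-tetramethyl-1,3,2-dioxaborolane | COc1c(Br)cc(cc1Br)B1OC(C)(C)C(C)(C)O1 | intermediate (not isolated)
6 | 3,5-dibromo-4-methoxyphenol | COc1c(Br)cc(O)cc1Br | intermediate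
7 | 2,3,5-tribromo-4-methoxyphenol | COc1c(Br)cc(O)c(Br)c1Br | intermediate
8 | diethyl 3,6-dioxo-2,5-bis(2,3,5-tribromo-4-methoxyphenoxy)cyclohexa-1,4-diene-1,4-dicarboxylate | CCOC(=O)C1=C(Oc2cc(Br)c(OC)c(Br)c2Br)C(=O)C(C(=O)OCC)=C(Oc2cc(Br)c(OC)c(Br)c2Br)C1=O | intermediate
9 | diethyl 2,5-dihydroxy-3,6-bis(2,3,5-tribromo-4-methoxyphenoxy)terephthalate | CCOC(=O)c1c(O)c(Oc2cc(Br)c(OC)c(Br)c2Br)c(C(=O)OCC)c(O)c1Oc1cc(Br)c(OC)c(Br)c1Br | intermediate
10 | 2,5-dihydroxy-3,6-bis(2,3,5-tribromo-4-methoxyphenoxy)terephthalic acid | OC(=O)c1c(O)c(Oc2cc(Br)c(OC)c(Br)c2Br)c(C(=O)O)c(O)c1Oc1cc(Br)c(OC)c(Br)c1Br | intermediate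
11 | 2,5-dibromo-3,6-bis(2,3,5-tribromo-4-methoxyphenoxy)cyclohexa-2,5-diene-1,4-dione | COc1c(Br)cc(OC2=C(Br)C(=O)C(Oc3cc(Br)c(OC)c(Br)c3Br)=C(Br)C2=O)c(Br)c1Br | intermediate (not isolated)
12 | 2,5-dibromo-3,6-bis(2,3,5-tribromo-4-methoxyphenoxy)benzene-1,4-diol | COc1c(Br)cc(Oc2c(O)c(Br)c(Oc3cc(Br)c(OC)c(Br)c3Br)c(O)c2Br)c(Br)c1Br | intermediate
13 | 2,5-dibromo-3,6-bis(2,3,5-tribromo-4-hydroxyphenoxy)benzene-1,4-diol (CNP0163357.0, achiral) | Oc1c(Br)cc(Oc2c(O)c(Br)c(Oc3cc(Br)c(O)c(Br)c3Br)c(O)c2Br)c(Br)c1Br | target

**Count**

Total steps: 9. Longest linear sequence: 7 steps (1 → 2 → 3 → 8 → 9 → 10 → 12 → 13; the branch from 4 through 6 and 7 is equally long).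

**Steps most likely to fail**

Step 8. Oxidation of the central hydroquinone may outrun ipso attack, the quinone stage may shed an aryloxy group by solvolysis, or the lone outer-ring C–H may be brominated on long exposure. The fallback sets out from 10 and comes back at 12, and splits the exchange into two known operations. Acid 10 is protodecarboxylated with catalytic Cu2O/1,10-phenanthroline in NMP–quinoline at about 160 °C under argon to 2,5-bis(2,3,5-tribromo-4-methoxyphenoxy)benzene-1,4-diol F1. Its two central C–H positions, each ortho to a hydroxyl and far more electron-rich than the outer rings, are then brominated with Br2 in AcOH, the mixture passing through quinone 11, and dithionite work-up should give 12.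

Step 5. Electron transfer from the phenoxide to the strongly oxidising bromoquinone may compete (returning 2 and giving phenoxyl-derived dimers), or the reaction may stop after one substitution. The fallback sets out from 1 and comes back at 9; it forms the aryl ethers by conjugate addition to a halogen-free quinone. Compound 1 is oxidised with CAN in aqueous MeCN at 0 °C to diethyl 3,6-dioxocyclohexa-1,4-diene-1,4-dicarboxylate F2. Phenol 7 with catalytic base adds through oxygen at a ring CH carbon, β to a ring carbonyl and an ester, and the adduct tautomerises to diethyl 2,5-dihydroxy-3-(2,3,5-tribromo-4-methoxyphenoxy)terephthalate F3. Ag2O re-oxidises this to diethyl 3,6-dioxo-2-(2,3,5-tribromo-4-methoxyphenoxy)cyclohexa-1,4-diene-1,4-dicarboxylate F4, and a second addition of 7 at the remaining CH carbon should give 9 directly, which also makes step 6 unnecessary.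

Step 7. Hydrolysis of esters flanked by two ortho substituents and conjugated to a phenoxide may be slow or incomplete, and the forcing alkali then needed may cause decomposition. The fallback sets out from 1 and comes back at 10; it carries the carboxyl groups as esters that are cleaved at silicon, away from the crowded carbonyl. Compound 1 is transesterified with 2-(trimethylsilyl)ethanol (Ti(OiPr)4 cat., toluene, reflux, removal of EtOH) to bis[2-(trimethylsilyl)ethyl] 2,5-dihydroxyterephthalate F5, which is taken through the same sequence. NBS in MeCN should give bis[2-(trimethylsilyl)ethyl] 2,5-dibromo-3,6-dihydroxyterephthalate F6. CAN should give bis[2-(trimethylsilyl)ethyl] 2,5-dibromo-3,6-dioxocyclohexa-1,4-diene-1,4-dicarboxylate F7. The sodium salt of 7 should give bis[2-(trimethylsilyl)ethyl] 3,6-dioxo-2,5-bis(2,3,5-tribromo-4-methoxyphenoxy)cyclohexa-1,4-diene-1,4-dicarboxylate F8. Dithionite should give bis[2-(trimethylsilyl)ethyl] 2,5-dihydroxy-3,6-bis(2,3,5-tribromo-4-methoxyphenoxy)terephthalate F9. Bu4NF in THF then releases both acids by fluoride-induced fragmentation to give 10.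

**Further compounds**

F1 | step 8 | 2,5-bis(2,3,5-tribromo-4-methoxyphenoxy)benzene-1,4-diol | COc1c(Br)cc(Oc2cc(O)c(Oc3cc(Br)c(OC)c(Br)c3Br)cc2O)c(Br)c1Br
F2 | step 5 | diethyl 3,6-dioxocyclohexa-1,4-diene-1,4-dicarboxylate | CCOC(=O)C1=CC(=O)C(C(=O)OCC)=CC1=O
F3 | step 5 | diethyl 2,5-dihydroxy-3-(2,3,5-tribromo-4-methoxyphenoxy)terephthalate | CCOC(=O)c1cc(O)c(C(=O)OCC)c(Oc2cc(Br)c(OC)c(Br)c2Br)c1O
F4 | step 5 | diethyl 3,6-dioxo-2-(2,3,5-tribromo-4-methoxyphenoxy)cyclohexa-1,4-diene-1,4-dicarboxylate | CCOC(=O)C1=CC(=O)C(C(=O)OCC)=C(Oc2cc(Br)c(OC)c(Br)c2Br)C1=O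
F5 | step 7 | bis[2-(trimethylsilyl)ethyl] 2,5-dihydroxyterephthalate | C[Si](C)(C)CCOC(=O)c1cc(O)c(C(=O)OCC[Si](C)(C)C)cc1O
F6 | step 7 | bis[2-(trimethylsilyl)ethyl] 2,5-dibromo-3,6-dihydroxyterephthalate | C[Si](C)(C)CCOC(=O)c1c(Br)c(O)c(C(=O)OCC[Si](C)(C)C)c(Br)c1O
F7 | step 7 | bis[2-(trimethylsilyl)ethyl] 2,5-dibromo-3,6-dioxocyclohexa-1,4-diene-1,4-dicarboxylate | C[Si](C)(C)CCOC(=O)C1=C(Br)C(=O)C(C(=O)OCC[Si](C)(C)C)=C(Br)C1=O
F8 | step 7 | bis[2-(trimethylsilyl)ethyl] 3,6-dioxo-2,5-bis(2,3,5-tribromo-4-methoxyphenoxy)cyclohexa-1,4-diene-1,4-dicarboxylate | C[Si](C)(C)CCOC(=O)C1=C(Oc2cc(Br)c(OC)c(Br)c2Br)C(=O)C(C(=O)OCC[Si](C)(C)C)=C(Oc2cc(Br)c(OC)c(Br)c2Br)C1=O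
F9 | step 7 | bis[2-(trimethylsilyl)ethyl] 2,5-dihydroxy-3,6-bis(2,3,5-tribromo-4-methoxyphenoxy)terephthalate | C[Si](C)(C)CCOC(=O)c1c(O)c(Oc2cc(Br)c(OC)c(Br)c2Br)c(C(=O)OCC[Si](C)(C)C)c(O)c1Oc1cc(Br)c(OC)c(Br)c1Br
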